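## Retrosynthetic overview

1. Target 22 comes from the bis-benzyl ether 21 by hydrogenolysis. The spiro centre of 21 is set by a chiral-phosphoric-acid-controlled O→N ring switch of the racemic spiro-imidate 19.
2. 19 comes from a one-step, three-component union of 3-methoxybenzyne (from 15), isocyanide 14 and peri-lactone 12. The isocyanide carbon acts as a carbamoyl-anion equivalent and attacks the electrophilic aryne carbon (the future aryl–C(=O)N bond); the aryl anion so formed acylates the lactone carbonyl (the future spiro carbon).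
3. 12 comes from bromonaphthyl acetate 10 by peri carbonylative lactonisation; 10 from acetate 9; 9 by benzannulation of butenoic acid 6; 6 by Wittig reaction of 4-(benzyloxy)benzaldehyde 4.
4. Ring order: second naphthalene ring (step 3), peri-lactone ring (step 5), imidate ring spiro-fused to the naphthofuran (step 7), lactam ring by O→N switch (step 8).

Assumption: the spiro N,O-ketal is configurationally stable under neutral conditions at room temperature, and the sense of induction in step 8 is settled in the first run (the (R)-acid is written; its mirror image is used if it gives the (R)-product).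

## Route

Step 1
Reactants: 1 triphenylphosphine hydrobromide; 2 (E)-but-2-enoic acid (crotonic acid)
Product: 3 (1-carboxypropan-2-yl)triphenylphosphonium bromide (racemic)
Conditions: neat melt, 150 °C, 2 h; trituration with acetone/Et2O
Reagents that add atoms: none
Why: Conjugate (phospha-Michael) addition of the phosphine to the protonated enoic acid gives the β-phosphonium acid, whose racemic centre is destroyed in step 2.

Step 2
Reactants: 3 (1-carboxypropan-2-yl)triphenylphosphonium bromide; 4 4-(benzyloxy)benzaldehyde
Product: 6 4-[4-(benzyloxy)phenyl]-3-methylbut-3-enoic acid (E/Z mixture), via phosphorus ylide carboxylate 5 (not isolated)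
Conditions: KOC(CH3)3 (2.2 equiv), THF, 0 °C; then 4, 0 °C to rt; aqueous HCl work-up
Reagents that add atoms: none
Why: Wittig olefination of the aldehyde by the carboxylate-bearing non-stabilised ylide gives the β,γ-unsaturated acid, and the alkene geometry does not matter because step 3 equilibrates it.

Step 3
Reactants: 6 4-[4-(benzyloxy)phenyl]-3-methylbut-3-enoic acid (E/Z mixture)
Product: 9 7-(benzyloxy)-3-methylnaphthalen-1-yl acetate, via mixed acetic anhydride 7 (not isolated), via 7-(benzyloxy)-3-methylnaphthalen-1-ol 8 (not isolated)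
Conditions: Ac2O, NaOAc, reflux (140 °C), 4 h
Reagents that add atoms: acetic anhydride, CC(=O)OC(C)=O
Why: Stobbe-type benzannulation: the mixed anhydride, with E/Z equilibration through its dienolate, undergoes intramolecular Friedel–Crafts acylation at the only kind of ortho position of the para-substituted ring, then enolises to the naphthol, which is acetylated in the flask.

Step 4
Reactants: 9 7-(benzyloxy)-3-methylnaphthalen-1-yl acetate
Product: 10 7-(benzyloxy)-8-bromo-3-methylnaphthalen-1-yl acetate
Conditions: N-bromosuccinimide (1.05 equiv), MeCN, 0 °C to rt, dark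
Reagents that add atoms: N-bromosuccinimide, O=C1CCC(=O)N1Br
Why: Electrophilic aromatic bromination goes to the alpha position ortho to the benzyloxy group (the 1-position of a 2-alkoxynaphthalene), while the acetate keeps the other ring deactivated.

Step 5
Reactants: 10 7-(benzyloxy)-8-bromo-3-methylnaphthalen-1-yl acetate
Product: 12 3-(benzyloxy)-7-methyl-2H-naphtho[1,8-bc]furan-2-one, via 7-(benzyloxy)-8-bromo-3-methylnaphthalen-1-ol 11 (not isolated)
Conditions: K2CO3 (1.2 equiv), MeOH, rt, 1 h; evaporate; then CO (1 atm), Pd(OAc)2 (5 mol%), 4,5-bis(diphenylphosphino)-9,9-dimethylxanthene (6 mol%), 1,4-dioxane, 100 °C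
Reagents that add atoms: carbon monoxide, [C-]#[O+]
Why: Methanolysis frees the naphthoxide, and palladium-catalysed intramolecular aryloxycarbonylation (oxidative addition of the C–Br bond to zerovalent palladium, CO insertion, capture of the acyl palladium by the peri oxygen) closes the lactone.

Step 6
Reactants: 13 2-(benzyloxy)ethan-1-amine
Product: 14 [(2-isocyanoethoxy)methyl]benzene (2-(benzyloxy)ethyl isocyanide)
Conditions: CHCl3 (1.1 equiv), 50% aqueous NaOH, benzyltriethylammonium chloride (2 mol%), CH2Cl2, 40 °C
Reagents that add atoms: chloroform, ClC(Cl)Cl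
Why: Hofmann carbylamine reaction under phase transfer: dichlorocarbene is taken up by the primary amine and two dehydrochlorinations give the isocyanide.

Step 7
Reactants: 12 3-(benzyloxy)-7-methyl-2H-naphtho[1,8-bc]furan-2-one; 14 [(2-isocyanoethoxy)methyl]benzene; 15 3-methoxy-2-(trimethylsilyl)phenyl trifluoromethanesulfonate
Product: 19 rac-N-[2-(benzyloxy)ethyl]-3'-(benzyloxy)-7-methoxy-7'-methyl-3H-spiro[2-benzofuran-1,2'-naphtho[1,8-bc]furan]-3-imine, via 3-methoxybenzyne 16 (not isolated), via aryl anion nitrilium zwitterion 17 (not isolated), via alkoxide nitrilium zwitterion 18 (not isolated)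
Conditions: 15 (1.6 equiv), 14 (1.6 equiv), KF (3.2 equiv), 18-crown-6 (3.2 equiv), THF, 0 °C to rt, 12 h; filtration through basic alumina (no acid, no silica)
Reagents that add atoms: none
Why: Proposed new method: fluoride unmasks the aryne, the isocyanide carbon (a carbamoyl-anion equivalent) adds to the aryne carbon remote from OMe, and the aryl anion ortho to OMe attacks the strained, planar peri-lactone carbonyl from above the naphthalene plane, after which the tetrahedral alkoxide closes 5-exo onto the nitrilium to give the spiro-imidate (if the alkoxide first expels the peri-naphthoxide, re-addition is fast and only nitrilium capture is irreversible); the closest known reaction is the aryne/isocyanide/carbonyl three-component coupling with aldehydes, ketones and quinones that gives iminoisobenzofurans, and the spiro centre is formed racemic here.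

Step 8
Reactants: 19 rac-N-[2-(benzyloxy)ethyl]-3'-(benzyloxy)-7-methoxy-7'-methyl-3H-spiro[2-benzofuran-1,2'-naphtho[1,8-bc]furan]-3-imine
Product: 21 (S)-3'-(benzyloxy)-2-[2-(benzyloxy)ethyl]-7-methoxy-7'-methylspiro[isoindoline-1,2'-naphtho[1,8-bc]furan]-3-one, via oxocarbenium amide ion pair 20 (not isolated)
Conditions: (R)-3,3'-bis(2,4,6-triisopropylphenyl)-1,1'-binaphthyl-2,2'-diyl hydrogen phosphate (10 mol%), 5 Å molecular sieves, toluene, 50 °C
Reagents that add atoms: none
Why: Proposed new method: N-protonation of the cyclic imidate makes the amide a neutral leaving group, C–O ionisation gives a planar oxocarbenium ion stabilised by the furan oxygen and the 2-benzyloxynaphthyl ring (the racemic centre is erased), and the amide N–H, hydrogen-bonded to the chiral phosphate, closes on one face to the far more stable lactam, setting the (S) centre irreversibly (a stereoablative dynamic kinetic asymmetric transformation); the closest known reactions are the acid-catalysed iminophthalan-to-isoindolinone (Mumm/Chapman-type) rearrangement and chiral phosphoric acid-catalysed N,O-ketal formation through N-acyliminium or oxocarbenium ion pairs.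

Step 9
Reactants: 21 (S)-3'-(benzyloxy)-2-[2-(benzyloxy)ethyl]-7-methoxy-7'-methylspiro[isoindoline-1,2'-naphtho[1,8-bc]furan]-3-one
Product: 22 (S)-3'-hydroxy-2-(2-hydroxyethyl)-7-methoxy-7'-methylspiro[isoindoline-1,2'-naphtho[1,8-bc]furan]-3-one
Conditions: H2 (1 atm), palladium on carbon (10 wt% Pd), EtOAc/EtOH, rt; stop at full conversion, filter
Reagents that add atoms: none
Why: Catalytic hydrogenolysis removes the aryl and the alkyl benzyl ether under neutral conditions, while the fully substituted spiro C–O bond cannot lie flat on the metal and nothing ionises the N,O-ketal, so the (S) centre from step 8 is carried through unchanged.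

## Compound list

1 | triphenylphosphine hydrobromide | [PH+](c1ccccc1)(c1ccccc1)c1ccccc1.[Br-] | starting material
2 | (E)-but-2-enoic acid | C/C=C/C(=O)O | starting material
3 | (1-carboxypropan-2-yl)triphenylphosphonium bromide (racemic) | CC(CC(=O)O)[P+](c1ccccc1)(c1ccccc1)c1ccccc1.[Br-] | intermediate
4 | 4-(benzyloxy)benzaldehyde | O=Cc1ccc(OCc2ccccc2)cc1 | starting material
5 | potassium 3-(triphenyl-λ5-phosphanylidene)butanoate (ylide, formed in the flask) | CC(CC(=O)[O-])=P(c1ccccc1)(c1ccccc1)c1ccccc1.[K+] | intermediate
6 | 4-[4-(benzyloxy)phenyl]-3-methylbut-3-enoic acid (E/Z mixture) | CC(CC(=O)O)=Cc1ccc(OCc2ccccc2)cc1 | intermediate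
7 | acetic 4-[4-(benzyloxy)phenyl]-3-methylbut-3-enoic anhydride (formed in the flask) | CC(=O)OC(=O)CC(C)=Cc1ccc(OCc2ccccc2)cc1 | intermediate
8 | 7-(benzyloxy)-3-methylnaphthalen-1-ol (formed in the flask) | Cc1cc(O)c2cc(OCc3ccccc3)ccc2c1 | intermediate
9 | 7-(benzyloxy)-3-methylnaphthalen-1-yl acetate | CC(=O)Oc1cc(C)cc2ccc(OCc3ccccc3)cc12 | intermediate
10 | 7-(benzyloxy)-8-bromo-3-methylnaphthalen-1-yl acetate | CC(=O)Oc1cc(C)cc2ccc(OCc3ccccc3)c(Br)c12 | intermediate
11 | 7-(benzyloxy)-8-bromo-3-methylnaphthalen-1-ol (formed in the flask, present as its potassium salt) | Cc1cc(O)c2c(Br)c(OCc3ccccc3)ccc2c1 | intermediate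
12 | 3-(benzyloxy)-7-methyl-2H-naphtho[1,8-bc]furan-2-one | O=C1Oc2cc(C)cc3ccc(OCc4ccccc4)c1c23 | intermediate
13 | 2-(benzyloxy)ethan-1-amine | NCCOCc1ccccc1 | starting material
14 | [(2-isocyanoethoxy)methyl]benzene | [C-]#[N+]CCOCc1ccccc1 | intermediate
15 | 3-methoxy-2-(trimethylsilyl)phenyl trifluoromethanesulfonate | COc1cccc(OS(=O)(=O)C(F)(F)F)c1[Si](C)(C)C | starting material
16 | 3-methoxybenzyne (formed in the flask) | COC1=CC=CC#C1 | intermediate
17 | 2-{[2-(benzyloxy)ethyl]nitrilio-methylidyne}-6-methoxybenzen-1-ide (aryl anion nitrilium zwitterion, formed in the flask) | COc1cccc(C#[N+]CCOCc2ccccc2)[c-]1 | intermediate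
18 | alkoxide nitrilium zwitterion from addition of 17 to the carbonyl of 12 (formed in the flask) | COc1cccc(C#[N+]CCOCc2ccccc2)c1C1([O-])Oc2cc(C)cc3ccc(OCc4ccccc4)c1c23 | intermediate
19 | rac-N-[2-(benzyloxy)ethyl]-3'-(benzyloxy)-7-methoxy-7'-methyl-3H-spiro[2-benzofuran-1,2'-naphtho[1,8-bc]furan]-3-imine | COc1cccc2c1C1(Oc3cc(C)cc4ccc(OCc5ccccc5)c1c34)OC2=NCCOCc1ccccc1 | intermediate
20 | 3-(benzyloxy)-2-(2-{[2-(benzyloxy)ethyl]carbamoyl}-6-methoxyphenyl)-7-methylnaphtho[1,8-bc]furan-1-ium (formed in the flask as its chiral phosphate ion pair) | COc1cccc(C(=O)NCCOCc2ccccc2)c1C1=[O+]c2cc(C)cc3ccc(OCc4ccccc4)c1c23 | intermediate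
21 | (S)-3'-(benzyloxy)-2-[2-(benzyloxy)ethyl]-7-methoxy-7'-methylspiro[isoindoline-1,2'-naphtho[1,8-bc]furan]-3-one | COc1cccc2c1[C@]1(Oc3cc(C)cc4ccc(OCc5ccccc5)c1c34)N(CCOCc1ccccc1)C2=O | intermediate
22 | (S)-3'-hydroxy-2-(2-hydroxyethyl)-7-methoxy-7'-methylspiro[isoindoline-1,2'-naphtho[1,8-bc]furan]-3-one | COc1cccc2c1[C@]1(Oc3cc(C)cc4ccc(O)c1c34)N(CCO)C2=O | target

## Step count and risks

Total step count: 9. Longest linear sequence: 8 (steps 1 to 5, then 7 to 9); step 6 is a one-step side branch.

**Step 7 (lactone as the carbonyl partner of the aryne coupling).** The lactone may react too slowly with the aryl anion, or fluoride may open it and the naphthoxide may arylate. The fallback uses an aldehyde, the established partner for this coupling, and adds the missing oxidation afterwards. It sets out from 12. Reduction with (i-Bu)2AlH (CH2Cl2, −78 °C) gives the lactol 3-(benzyloxy)-7-methyl-2H-naphtho[1,8-bc]furan-2-ol F1. Its open hydroxy-aldehyde form is O-allylated (allyl bromide, K2CO3, DMF) to 8-(allyloxy)-2-(benzyloxy)-6-methyl-1-naphthaldehyde F2. F2, 14 and 15 under the KF/18-crown-6 conditions give 3-[8-(allyloxy)-2-(benzyloxy)-6-methylnaphthalen-1-yl]-N-[2-(benzyloxy)ethyl]-4-methoxy-2-benzofuran-1(3H)-imine F3. Pd(PPh3)4 with morpholine removes the allyl group to give 7-(benzyloxy)-8-(3-{[2-(benzyloxy)ethyl]imino}-7-methoxy-1,3-dihydro-2-benzofuran-1-yl)-3-methylnaphthalen-1-ol F4. 2,3-Dichloro-5,6-dicyano-1,4-benzoquinone (CH2Cl2, 4 Å sieves, 0 °C) then abstracts the doubly benzylic hydride next to the ring oxygen, and the peri-hydroxyl closes onto the oxocarbenium ion. The fallback comes back to the route at 19.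

**Step 8 (enantioselective O→N ring switch).** The selectivity may be low, or the imidate may tie up the acid. The fallback replaces asymmetric catalysis by resolution. It sets out from 19. CF3CO2H (5 mol%, CH2Cl2, rt) gives rac-3'-(benzyloxy)-2-[2-(benzyloxy)ethyl]-7-methoxy-7'-methylspiro[isoindoline-1,2'-naphtho[1,8-bc]furan]-3-one F5. Preparative chromatography on an amylose tris(3,5-dimethylphenylcarbamate) stationary phase (supercritical CO2/MeOH) separates the enantiomers. The (S)-enantiomer is 21, where the route is rejoined; the (R)-enantiomer can be re-equilibrated with acid and recycled.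

**Step 5 (carbonylative peri-lactonisation of a doubly flanked aryl bromide).** Oxidative addition or ring closure to the strained lactone may fail. The fallback replaces palladium carbonylation by carboxylation of an aryllithium. It sets out from 10. K2CO3/MeOH followed by acidic work-up gives 11, this time isolated. NaH (1.0 equiv), then tert-butyllithium (2.1 equiv, THF, −78 °C; bromine–lithium exchange on the sodium naphthoxide), CO2 and aqueous HCl give 2-(benzyloxy)-8-hydroxy-6-methyl-1-naphthoic acid F6. Dehydration (TsOH cat., toluene, reflux, Dean–Stark) closes the lactone, and the fallback comes back at 12.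

## Further compounds

F1 | step 7 | 3-(benzyloxy)-7-methyl-2H-naphtho[1,8-bc]furan-2-ol (racemic) | OC1Oc2cc(C)cc3ccc(OCc4ccccc4)c1c23
F2 | step 7 | 8-(allyloxy)-2-(benzyloxy)-6-methyl-1-naphthaldehyde | O=Cc1c(OCc2ccccc2)ccc2cc(C)cc(OCC=C)c12
F3 | step 7 | 3-[8-(allyloxy)-2-(benzyloxy)-6-methylnaphthalen-1-yl]-N-[2-(benzyloxy)ethyl]-4-methoxy-2-benzofuran-1(3H)-imine (racemic) | COc1cccc2c1C(c1c(OCc3ccccc3)ccc3cc(C)cc(OCC=C)c13)OC2=NCCOCc1ccccc1
F4 | step 7 | 7-(benzyloxy)-8-(3-{[2-(benzyloxy)ethyl]imino}-7-methoxy-1,3-dihydro-2-benzofuran-1-yl)-3-methylnaphthalen-1-ol (racemic) | COc1cccc2c1C(c1c(OCc3ccccc3)ccc3cc(C)cc(O)c13)OC2=NCCOCc1ccccc1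
F5 | step 8 | rac-3'-(benzyloxy)-2-[2-(benzyloxy)ethyl]-7-methoxy-7'-methylspiro[isoindoline-1,2'-naphtho[1,8-bc]furan]-3-one | COc1cccc2c1C1(Oc3cc(C)cc4ccc(OCc5ccccc5)c1c34)N(CCOCc1ccccc1)C2=O
F6 | step 5 | 2-(benzyloxy)-8-hydroxy-6-methyl-1-naphthoic acid | OC(=O)c1c(OCc2ccccc2)ccc2cc(C)cc(O)c12
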